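The tetrahydrofuran ring B (C3a, C4, O5, C6, C6a of the furo[3,4-c]furan-1-one) is cut at C4–O5 and C6–C6a. This leaves silyl-protected protocatechualdehyde and a three-carbon dipole, nucleophilic at C6a and electrophilic at C4, which is stored as a cyclopropane fused to lactone ring A. In one operation catalytic MgI2 opens the strained C4–C6a bond, the stabilised enolate adds reversibly to the aldehyde, and only the aldolate cis to the CH2I arm can close ring B. The step exploits the 1,3-relation of C6a (alpha to C1=O) and C4 and the obligatory cis fusion of rings A and B. C3, secured by enzymatic resolution, relays all other centres.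

Key step: step 9

Remark on the chemistry: product numbering (C1 carbonyl, O2, C3, C3a, C4, O5, C6, C6a) is used for all intermediates. Ring A is the lactone and ring B the tetrahydrofuran. The extra ester at C6a is a temporary activating group that step 10 removes.

Step 1
Reactants: 1 vanillin
Product: 2 4-(tert-butyldimethylsilyloxy)-3-methoxybenzaldehyde
Conditions: TBSCl, imidazole, DMF, 0 °C to rt
Reagents that add atoms: tert-butyldimethylsilyl chloride, CC(C)(C)[Si](C)(C)Cl
Why: Imidazole-promoted silyl ether formation masks the phenol and leaves the aldehyde untouched.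

Step 2
Reactants: 2 4-(tert-butyldimethylsilyloxy)-3-methoxybenzaldehyde
Product: 3 rac-1-[4-(tert-butyldimethylsilyloxy)-3-methoxyphenyl]prop-2-en-1-ol
Conditions: CH2=CHMgBr, THF, -78 to 0 °C; then H2O
Reagents that add atoms: vinylmagnesium bromide, C=C[Mg]Br
Why: Grignard 1,2-addition to the aldehyde gives the racemic allylic alcohol, and the aryl silyl ether tolerates the reagent at low temperature.

Step 3
Reactants: 3 rac-1-[4-(tert-butyldimethylsilyloxy)-3-methoxyphenyl]prop-2-en-1-ol
Product: 4 (S)-1-[4-(tert-butyldimethylsilyloxy)-3-methoxyphenyl]prop-2-en-1-ol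
Conditions: Novozym 435 (immobilised Candida antarctica lipase B), vinyl acetate, MTBE, 30 °C, stopped just past half conversion; chromatography
Reagents that add atoms: none
Why: In this lipase-catalysed kinetic resolution the R alcohol (aryl large, vinyl medium, Kazlauskas rule) is acetylated, so the S alcohol that carries the future C3 centre is recovered.

Step 4
Reactants: 5 Meldrum's acid; 6 2,2,2-trichloroethanol
Product: 7 3-oxo-3-(2,2,2-trichloroethoxy)propanoic acid (mono-trichloroethyl malonate)
Conditions: toluene, 110 °C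
Reagents that add atoms: none
Why: Thermal alcoholysis of Meldrum's acid opens the ring to the malonic half ester with loss of acetone.

Step 5
Reactants: 4 (S)-allylic alcohol; 7 mono-trichloroethyl malonate
Product: 8 (S)-1-[4-(tert-butyldimethylsilyloxy)-3-methoxyphenyl]allyl 2,2,2-trichloroethyl malonate
Conditions: DCC, DMAP (cat.), CH2Cl2, 0 °C
Reagents that add atoms: none
Why: Steglich esterification acylates the oxygen without touching the C–O bond of the stereocentre, so the configuration is retained.

Step 6
Reactants: 8 mixed malonate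
Product: 9 (S)-1-[4-(tert-butyldimethylsilyloxy)-3-methoxyphenyl]allyl 2,2,2-trichloroethyl 2-iodomalonate (epimers at CHI)
Conditions: NaH, THF, 0 °C; NIS, dark; then H2O
Reagents that add atoms: N-iodosuccinimide, O=C1CCC(=O)N1I
Why: Electrophilic alpha-iodination of the sodium malonate enolate is much faster than iodination of the arene and installs the weak C–I bond needed for atom transfer.

Step 7
Reactants: 9 iodomalonate
Product: 11 2,2,2-trichloroethyl (1R,4S,5S)-4-[4-(tert-butyldimethylsilyloxy)-3-methoxyphenyl]-2-oxo-3-oxabicyclo[3.1.0]hexane-1-carboxylate (aryl anti to the cyclopropane CH2), via iodomethyl lactone 10 (not isolated)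
Conditions: dilauroyl peroxide (10 mol %), benzene, 80 °C; then DBU, 0 °C to rt; chromatography
Reagents that add atoms: none
Why: Iodine-atom-transfer radical cyclisation (5-exo-trig) through a Beckwith–Houk chair with the aryl group pseudo-equatorial should place the CH2I arm at C3a trans to the aryl group at C3, and DBU then closes the necessarily cis-fused cyclopropane by 3-exo-tet alkylation of the malonate-type anion (the minor cis-lactone gives a separable endo-aryl isomer).

Step 8
Reactants: 12 3,4-dihydroxybenzaldehyde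
Product: 13 3,4-bis(tert-butyldimethylsilyloxy)benzaldehyde
Conditions: TBSCl (2.4 equiv), imidazole, DMF, rt
Reagents that add atoms: tert-butyldimethylsilyl chloride, CC(C)(C)[Si](C)(C)Cl
Why: Double silyl ether formation masks the catechol with the same group as in 11, so one final operation frees all three phenols.

Step 9
Reactants: 11 cyclopropane-fused lactone ester; 13 3,4-bis(tert-butyldimethylsilyloxy)benzaldehyde
Product: 16 2,2,2-trichloroethyl (3S,3aR,6R,6aS)-6-[3,4-bis(tert-butyldimethylsilyloxy)phenyl]-3-[4-(tert-butyldimethylsilyloxy)-3-methoxyphenyl]-1-oxotetrahydro-1H,3H-furo[3,4-c]furan-6a-carboxylate (cis-fused, both aryl groups exo), via iodo enolate 14 (not isolated), via cis-aldolate 15 (not isolated)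
Conditions: MgI2 (30 mol %), 13 (1.5 equiv), 4 Å molecular sieves, THF, 65 °C, sealed tube
Reagents that add atoms: none
Why: Proposed new method: MgI2 chelates the lactone and ester carbonyl groups of 11, iodide opens the C6a–C4 cyclopropane bond by SN2 attack at the unsubstituted CH2 (the exocyclic bond that overlaps best with both carbonyl π systems), and the malonate-type magnesium enolate 14 adds reversibly to 13 before the alkoxide displaces iodide and returns the catalyst. The closest known reaction types are the MgI2-catalysed ring expansion of spirocyclopropyl oxindoles with imines, the MgI2/pybox-catalysed [3+2] annulation of aryl-substituted cyclopropane-1,1-diesters with aldehydes and the iodide-induced ring opening/aldol reaction of cyclopropyl ketones, but a donor-free, lactone-fused cyclopropane has not been joined to an aldehyde in this way. Ring B closes in the 5-exo-tet mode. C6a is controlled by ring strain, because aldolates formed anti to the CH2I arm cannot reach it and revert by retro-aldol cleavage (any re-closed cyclopropane is reopened by iodide), so that all material drains through cis-aldolate 15 into the cis-fused bicycle. C6 is controlled by the substrate, since in the chelated aldolate the aryl group turns away from the CH2I arm and in the closing envelope, whose pucker is fixed by the trans-diequatorial substituents of ring A, it lies pseudo-equatorial on the convex face, whereas the epimer must push it into the concave pocket under the lactone. The step needs selectivity for the cyclopropane over the benzylic C3–O2 bond and the ester alkyl group, which the weak Lewis acid in THF, the silyl-attenuated donor aryl group and the SN2-inert trichloroethyl group should secure.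

Step 10
Reactants: 16 annulated trichloroethyl ester
Product: 18 (3S,3aR,6S,6aS)-6-[3,4-bis(tert-butyldimethylsilyloxy)phenyl]-3-[4-(tert-butyldimethylsilyloxy)-3-methoxyphenyl]tetrahydro-1H,3H-furo[3,4-c]furan-1-one, via malonic half acid 17 (not isolated)
Conditions: Zn dust, AcOH/THF, rt; filtration, evaporation; then toluene, 100 °C
Reagents that add atoms: none
Why: Zinc-induced reductive fragmentation of the trichloroethyl ester is followed by thermal decarboxylation of the malonic half acid through its enol, whose ketonisation can only deliver hydrogen to the convex face because a trans-fused bicyclo[3.3.0] skeleton is prohibitively strained, so C6a is reset as S while C3, C3a and C6 are untouched.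

Step 11
Reactants: 18 tris-silyl furofuranone
Product: 19 (3S,3aR,6S,6aS)-6-(3,4-dihydroxyphenyl)-3-(4-hydroxy-3-methoxyphenyl)tetrahydro-1H,3H-furo[3,4-c]furan-1-one (target)
Conditions: HF·pyridine, pyridine, THF, 0 °C to rt, argon
Reagents that add atoms: none
Why: Fluoride-driven cleavage of the three aryl silyl ethers under acidic buffering avoids phenoxide formation and hence quinone methide opening of the benzylic C3–O2 and C6–O5 bonds.

Compound list
1 | vanillin | COc1cc(C=O)ccc1O | starting material
2 | 4-(tert-butyldimethylsilyloxy)-3-methoxybenzaldehyde | COc1cc(C=O)ccc1O[Si](C)(C)C(C)(C)C | intermediate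
3 | rac-1-[4-(tert-butyldimethylsilyloxy)-3-methoxyphenyl]prop-2-en-1-ol | COc1cc(C(O)C=C)ccc1O[Si](C)(C)C(C)(C)C | intermediate
4 | (S)-1-[4-(tert-butyldimethylsilyloxy)-3-methoxyphenyl]prop-2-en-1-ol | COc1cc([C@@H](O)C=C)ccc1O[Si](C)(C)C(C)(C)C | intermediate
5 | Meldrum's acid (2,2-dimethyl-1,3-dioxane-4,6-dione) | CC1(C)OC(=O)CC(=O)O1 | starting material
6 | 2,2,2-trichloroethanol | OCC(Cl)(Cl)Cl | starting material
7 | 3-oxo-3-(2,2,2-trichloroethoxy)propanoic acid | OC(=O)CC(=O)OCC(Cl)(Cl)Cl | intermediate
8 | (S)-1-[4-(tert-butyldimethylsilyloxy)-3-methoxyphenyl]allyl 2,2,2-trichloroethyl malonate | COc1cc([C@@H](OC(=O)CC(=O)OCC(Cl)(Cl)Cl)C=C)ccc1O[Si](C)(C)C(C)(C)C | intermediate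
9 | (S)-1-[4-(tert-butyldimethylsilyloxy)-3-methoxyphenyl]allyl 2,2,2-trichloroethyl 2-iodomalonate (epimers at CHI) | COc1cc([C@@H](OC(=O)C(I)C(=O)OCC(Cl)(Cl)Cl)C=C)ccc1O[Si](C)(C)C(C)(C)C | intermediate
10 | 2,2,2-trichloroethyl (4S,5S)-5-[4-(tert-butyldimethylsilyloxy)-3-methoxyphenyl]-4-(iodomethyl)-2-oxooxolane-3-carboxylate (epimers at C3 of the oxolane) | COc1cc([C@H]2OC(=O)C(C(=O)OCC(Cl)(Cl)Cl)[C@@H]2CI)ccc1O[Si](C)(C)C(C)(C)C | intermediate
11 | 2,2,2-trichloroethyl (1R,4S,5S)-4-[4-(tert-butyldimethylsilyloxy)-3-methoxyphenyl]-2-oxo-3-oxabicyclo[3.1.0]hexane-1-carboxylate | COc1cc([C@H]2OC(=O)[C@]3(C(=O)OCC(Cl)(Cl)Cl)C[C@H]23)ccc1O[Si](C)(C)C(C)(C)C | intermediate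
12 | 3,4-dihydroxybenzaldehyde | O=Cc1ccc(O)c(O)c1 | starting material
13 | 3,4-bis(tert-butyldimethylsilyloxy)benzaldehyde | O=Cc1ccc(O[Si](C)(C)C(C)(C)C)c(O[Si](C)(C)C(C)(C)C)c1 | intermediate
14 | iodomagnesium enolate of ring-opened 11 (beta-iodomethyl lactone enolate) | COc1cc([C@H]2OC([O-])=C(C(=O)OCC(Cl)(Cl)Cl)[C@@H]2CI)ccc1O[Si](C)(C)C(C)(C)C.[Mg+2].[I-] | intermediate
15 | iodomagnesium cis-aldolate (carbinol carbon cis to the CH2I arm) | COc1cc([C@H]2OC(=O)[C@](C(=O)OCC(Cl)(Cl)Cl)([C@H]([O-])c3ccc(O[Si](C)(C)C(C)(C)C)c(O[Si](C)(C)C(C)(C)C)c3)[C@@H]2CI)ccc1O[Si](C)(C)C(C)(C)C.[Mg+2].[I-] | intermediate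
16 | 2,2,2-trichloroethyl (3S,3aR,6R,6aS)-6-[3,4-bis(tert-butyldimethylsilyloxy)phenyl]-3-[4-(tert-butyldimethylsilyloxy)-3-methoxyphenyl]-1-oxotetrahydro-1H,3H-furo[3,4-c]furan-6a-carboxylate | COc1cc([C@H]2OC(=O)[C@@]3(C(=O)OCC(Cl)(Cl)Cl)[C@@H]2CO[C@@H]3c2ccc(O[Si](C)(C)C(C)(C)C)c(O[Si](C)(C)C(C)(C)C)c2)ccc1O[Si](C)(C)C(C)(C)C | intermediate
17 | (3S,3aR,6R,6aS)-6-[3,4-bis(tert-butyldimethylsilyloxy)phenyl]-3-[4-(tert-butyldimethylsilyloxy)-3-methoxyphenyl]-1-oxotetrahydro-1H,3H-furo[3,4-c]furan-6a-carboxylic acid | COc1cc([C@H]2OC(=O)[C@@]3(C(=O)O)[C@@H]2CO[C@@H]3c2ccc(O[Si](C)(C)C(C)(C)C)c(O[Si](C)(C)C(C)(C)C)c2)ccc1O[Si](C)(C)C(C)(C)C | intermediate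
18 | (3S,3aR,6S,6aS)-6-[3,4-bis(tert-butyldimethylsilyloxy)phenyl]-3-[4-(tert-butyldimethylsilyloxy)-3-methoxyphenyl]tetrahydro-1H,3H-furo[3,4-c]furan-1-one | COc1cc([C@H]2OC(=O)[C@H]3[C@@H]2CO[C@@H]3c2ccc(O[Si](C)(C)C(C)(C)C)c(O[Si](C)(C)C(C)(C)C)c2)ccc1O[Si](C)(C)C(C)(C)C | intermediate
19 | (3S,3aR,6S,6aS)-6-(3,4-dihydroxyphenyl)-3-(4-hydroxy-3-methoxyphenyl)tetrahydro-1H,3H-furo[3,4-c]furan-1-one | COc1cc([C@H]2OC(=O)[C@H]3[C@@H]2CO[C@@H]3c2ccc(O)c(O)c2)ccc1O | target

Total step count: 11. Longest linear sequence: 9 steps (1, 2, 3, 5, 6, 7, 9, 10, 11).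

Steps most likely to fail

Step 9. The donor-free cyclopropane may open too slowly. The uphill aldol addition to the electron-rich aldehyde may starve the ring closure. Facial selectivity at C6 may erode: the ester on the convex face crowds the exo position, and related ring closures that form the C6–C6a bond are known to place the aryl group endo. Iodide may also attack the benzylic C3–O2 bond.

The fallback uses known chemistry and closes ring B at O5–C6 instead. It sets out from 4 and returns at 18.
- Acylation of 4 with acryloyl chloride and Et3N should give the (S)-allyl acrylate F1.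
- Ring-closing metathesis with the second-generation Grubbs catalyst should give the (S)-5-aryl butenolide F2.
- Benzophenone-sensitised photoaddition of methanol anti to the aryl group should give the (4R,5S)-hydroxymethyl lactone F3, which is masked as its triethylsilyl ether F4.
- Addition of the lithium enolate of F4 (LDA, THF, -78 °C) to 13 gives the aldol carbinol mixture F5.
- MsCl and Et3N convert F5 into the mesylate F6, and DBU eliminates it to the silylated (E)-benzylidene lactone F7.
- AcOH/H2O/THF frees the (E)-benzylidene hydroxymethyl lactone F8, and catalytic DBU triggers the intramolecular oxa-Michael addition.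
- Oxygen adds to the E-alkene from the face of the CH2OH arm and C6a is protonated on the convex face. This anti addition should give the exo aryl group of 18.

Step 7. The ester prefers the rotamer that holds the radical away from the alkene. The 5-exo closure may therefore lag behind oligomerisation or hydrogen abstraction, and the trans/cis preference at C3a may be modest.

The fallback replaces the radical by a carbenoid. It sets out from 8 and returns at 11. Diazo transfer (4-acetamidobenzenesulfonyl azide, Et3N, MeCN) gives the diazomalonate F9. Rh2(OAc)4 in refluxing CH2Cl2 then effects the intramolecular cyclopropanation of the vinyl group, and the exo-aryl isomer is separated by chromatography.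

Step 10. Heating the half acid may ionise the benzylic C3–O2 bond, which would scramble C3, or carbon dioxide loss may stay incomplete.

The fallback replaces the thermal by a radical decarboxylation at room temperature. It sets out from 17, now isolated, and returns at 18. DCC coupling with 1-hydroxypyridine-2(1H)-thione gives the Barton ester F10. Visible-light photolysis with tert-butyl thiol (Barton decarboxylation) generates the C6a radical, which should abstract hydrogen on the convex face.

Further compounds
F1 | step 9 | (S)-1-[4-(tert-butyldimethylsilyloxy)-3-methoxyphenyl]allyl acrylate | COc1cc([C@@H](OC(=O)C=C)C=C)ccc1O[Si](C)(C)C(C)(C)C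
F2 | step 9 | (S)-5-[4-(tert-butyldimethylsilyloxy)-3-methoxyphenyl]furan-2(5H)-one | COc1cc([C@H]2OC(=O)C=C2)ccc1O[Si](C)(C)C(C)(C)C
F3 | step 9 | (4R,5S)-5-[4-(tert-butyldimethylsilyloxy)-3-methoxyphenyl]-4-(hydroxymethyl)oxolan-2-one | COc1cc([C@H]2OC(=O)C[C@@H]2CO)ccc1O[Si](C)(C)C(C)(C)C
F4 | step 9 | (4R,5S)-5-[4-(tert-butyldimethylsilyloxy)-3-methoxyphenyl]-4-(triethylsilyloxymethyl)oxolan-2-one | COc1cc([C@H]2OC(=O)C[C@@H]2CO[Si](CC)(CC)CC)ccc1O[Si](C)(C)C(C)(C)C
F5 | step 9 | aldol carbinol of F4 and 13 (mixture at the alpha and carbinol carbons) | COc1cc([C@H]2OC(=O)C(C(O)c3ccc(O[Si](C)(C)C(C)(C)C)c(O[Si](C)(C)C(C)(C)C)c3)[C@@H]2CO[Si](CC)(CC)CC)ccc1O[Si](C)(C)C(C)(C)C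
F6 | step 9 | mesylate of F5 | COc1cc([C@H]2OC(=O)C(C(OS(C)(=O)=O)c3ccc(O[Si](C)(C)C(C)(C)C)c(O[Si](C)(C)C(C)(C)C)c3)[C@@H]2CO[Si](CC)(CC)CC)ccc1O[Si](C)(C)C(C)(C)C
F7 | step 9 | (E)-alpha-[3,4-bis(tert-butyldimethylsilyloxy)benzylidene] lactone, triethylsilyl ether | COc1cc([C@H]2OC(=O)/C(=C/c3ccc(O[Si](C)(C)C(C)(C)C)c(O[Si](C)(C)C(C)(C)C)c3)[C@@H]2CO[Si](CC)(CC)CC)ccc1O[Si](C)(C)C(C)(C)C
F8 | step 9 | (E)-alpha-[3,4-bis(tert-butyldimethylsilyloxy)benzylidene]-beta-(hydroxymethyl) lactone | COc1cc([C@H]2OC(=O)/C(=C/c3ccc(O[Si](C)(C)C(C)(C)C)c(O[Si](C)(C)C(C)(C)C)c3)[C@@H]2CO)ccc1O[Si](C)(C)C(C)(C)C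
F9 | step 7 | (S)-1-[4-(tert-butyldimethylsilyloxy)-3-methoxyphenyl]allyl 2,2,2-trichloroethyl 2-diazomalonate | COc1cc([C@@H](OC(=O)C(=[N+]=[N-])C(=O)OCC(Cl)(Cl)Cl)C=C)ccc1O[Si](C)(C)C(C)(C)C
F10 | step 10 | 2-thioxopyridin-1(2H)-yl ester of acid 17 (Barton ester) | COc1cc([C@H]2OC(=O)[C@@]3(C(=O)ON4C=CC=CC4=S)[C@@H]2CO[C@@H]3c2ccc(O[Si](C)(C)C(C)(C)C)c(O[Si](C)(C)C(C)(C)C)c2)ccc1O[Si](C)(C)C(C)(C)C
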